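**Plan**
- Retrosynthetic cuts, in order: the ring A–ring B bond (imidoyl triflate plus pyrrolylboronic acid); the N–C(spiro) and C(spiro)–C(OMe) bonds of ring B (back to a lactone carbonyl, methyl propiolate, methanol and ammonia); the C3–C2(ring C) bond of the 12-membered ring (carbenoid); the C4–chain bond (conjugate addition); the pyrrole–acyl bond.
- Enabling feature: C3 of the tetrahydropyran is α to the C2 carbonyl of a δ-lactone (C2 is the future spiro carbon) and is also the carbon bonded to C2 of ring C, whose C5 already carries the (CH2)7 chain from C4. A diazo group at C3 therefore places a carbenoid within reach of the one free α-carbon of the tethered pyrrole.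
- Forward order: lactone ring (steps 1–2); chain and ring C joined to it (steps 3–6); 12-membered ansa ring (step 8); ring B as a spiro lactam (steps 9–12); ring A last (steps 13–14).
- Stereochemistry: C6 from (S)-propylene oxide; C4 by conjugate addition anti to the C6 methyl; C3 by base equilibration to the 3,4-trans lactone; the spiro carbon by reversible acid closure to the anomerically stabilised N,O-spiroaminal.

Key step: step 8

Numbering used throughout: tetrahydropyran atoms are O1, C2 (lactone carbonyl, later spiro carbon), C3, C4, C5, C6 (CHMe). Ring A is the terminal pyrrole, ring B the methoxy-2H-pyrrole, ring C the ansa pyrrole.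
Assumption: the lactol formed in step 9 equilibrates with its open hydroxy ynone, so it is locked as the methyl ketal before any conjugate addition.
Remark on the two propiolates: the ethyl ester serves in step 1, where the alkoxy group is lost on lactonisation; the methyl ester serves in step 9, so that the methanolic steps 9 to 11 cannot scramble the ester.

**Step 1**
Reactants: 1 (S)-propylene oxide; 2 ethyl propiolate
Product: 4 ethyl (S)-5-hydroxyhex-2-ynoate, via lithium ethyl propiolate 3 (not isolated)
Conditions: 2, n-BuLi, THF, −78 °C; BF3·OEt2; 1, −78 °C; aq. NH4Cl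
Reagents that add atoms: none
Why: BF3-promoted alkynylation of a terminal epoxide by a lithium acetylide occurs at the CH2 terminus at −78 °C, where the lithiated propiolate is stable, so the C–O stereocentre of 1 is carried unchanged into 4.

**Step 2**
Reactants: 4 ethyl (S)-5-hydroxyhex-2-ynoate
Product: 6 (S)-6-methyl-5,6-dihydro-2H-pyran-2-one, via ethyl (2Z,5S)-5-hydroxyhex-2-enoate 5 (not isolated)
Conditions: H2 (1 atm), Pd/CaCO3 poisoned with Pb(OAc)2, quinoline, EtOAc, rt; filter; p-TsOH·H2O (cat.), toluene, rt
Reagents that add atoms: none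
Why: Semihydrogenation over lead-poisoned palladium gives the Z-enoate, in which hydroxyl and ester are cis and lactonise under acid catalysis to the six-membered unsaturated lactone without touching C6.

**Step 3**
Reactants: 7 7-bromoheptanoic acid; 8 pyrrole
Product: 11 7-bromo-1-(1H-pyrrol-2-yl)heptan-1-one, via 7-bromoheptanoyl chloride 9 (not isolated), via pyrrol-1-ylmagnesium bromide 10 (not isolated)
Conditions: 7, (COCl)2, DMF (cat.), CH2Cl2, rt, evaporate; 8, EtMgBr, Et2O, 0 °C → rt; 9 in toluene, −40 → 0 °C; aq. NH4Cl
Reagents that add atoms: none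
Why: Acid chloride formation followed by C-acylation of the ambident pyrrolyl Grignard reagent at C2 is the classical route to 2-acylpyrroles, and at low temperature the acyl chloride is far more electrophilic than the primary bromide.

**Step 4**
Reactants: 11 7-bromo-1-(1H-pyrrol-2-yl)heptan-1-one
Product: 12 2-(7-bromoheptyl)-1H-pyrrole
Conditions: NaBH4, i-PrOH, reflux
Reagents that add atoms: none
Why: A 2-acylpyrrole is a vinylogous amide that NaBH4 in hot 2-propanol reduces past the carbinol, through an azafulvene, to the 2-alkylpyrrole, while a primary alkyl bromide is reduced only slowly by borohydride in a protic solvent.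

**Step 5**
Reactants: 12 2-(7-bromoheptyl)-1H-pyrrole
Product: 13 2-(7-bromoheptyl)-1-(tert-butyldimethylsilyl)-1H-pyrrole
Conditions: KN(SiMe3)2, THF, −78 °C; t-BuMe2SiCl, −78 → 0 °C
Reagents that add atoms: tert-butyldimethylsilyl chloride, CC(C)(C)[Si](C)(C)Cl
Why: N-silylation of the potassium pyrrolide masks the acidic N–H so that a Grignard reagent can be made at the chain terminus, and at −78 °C the silyl chloride is captured faster than the bromide is alkylated.

**Step 6**
Reactants: 13 2-(7-bromoheptyl)-1-(tert-butyldimethylsilyl)-1H-pyrrole; 6 (S)-6-methyl-5,6-dihydro-2H-pyran-2-one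
Product: 16 (4S,6S)-4-{7-[1-(tert-butyldimethylsilyl)-1H-pyrrol-2-yl]heptyl}-6-methyltetrahydro-2H-pyran-2-one, via Grignard reagent 14 (not isolated), via silyl ketene acetal 15 (not isolated)
Conditions: 13, Mg, THF, 40 °C; CuBr·SMe2 (10 mol %), Me3SiCl, THF, −78 °C; 6; aq. NH4Cl
Reagents that add atoms: none
Why: Copper-catalysed, Me3SiCl-accelerated 1,4-addition of a Grignard reagent to a 5,6-dihydro-2H-pyran-2-one is well established, and axial attack on the half-chair anti to the C6 methyl group should give the 4,6-trans lactone, which sets C4 as S.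

**Step 7**
Reactants: 16 (4S,6S)-4-{7-[1-(tert-butyldimethylsilyl)-1H-pyrrol-2-yl]heptyl}-6-methyltetrahydro-2H-pyran-2-one
Product: 19 (4S,6S)-3-diazo-6-methyl-4-[7-(1H-pyrrol-2-yl)heptyl]tetrahydro-2H-pyran-2-one, via 3-trifluoroacetyl lactone 17 (not isolated), via N-silyl diazo lactone 18 (not isolated)
Conditions: LiN(SiMe3)2, THF, −78 °C; CF3CO2CH2CF3; then MeSO2N3, Et3N, H2O, MeCN, rt; then Bu4NF, THF, 0 °C
Reagents that add atoms: methanesulfonyl azide, CS(=O)(=O)N=[N+]=[N-]
Why: Deacylative diazo transfer works on lactones because Claisen trifluoroacetylation of the enolate activates C3 for the sulfonyl azide, which leaves with the trifluoroacetyl group as an acyl sulfonamide, and fluoride then cleaves the N–Si bond without harming the acceptor-stabilised diazo group or the C4 and C6 centres.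

**Step 8**
Reactants: 19 (4S,6S)-3-diazo-6-methyl-4-[7-(1H-pyrrol-2-yl)heptyl]tetrahydro-2H-pyran-2-one
Product: 21 (3S,4S,6S)-ansa δ-lactone (6-methyltetrahydro-2H-pyran-2-one with C3 bonded to C2 of a 1H-pyrrole and C4 joined by a (CH2)7 chain to C5 of that pyrrole), via C3-epimer mixture 20 (not isolated)
Conditions: Rh2(O2CCMe3)4 (2 mol %), CH2Cl2, −78 → −40 °C, 19 added by syringe pump to a final 1 mM; then DBU (0.2 equiv), rt
Reagents that add atoms: none
Why: Rh2(O2CCMe3)4 expels N2 from 19 to give an electrophilic carbenoid at C3 of the lactone, the free α-carbon (C5) of the tethered pyrrole attacks it, and the zwitterion collapses by proton transfer to the 2,5-dialkylated pyrrole. The closest known reaction type is the rhodium- or copper-carbenoid C–H alkylation of N–H pyrroles and indoles at their nucleophilic carbon by α-alkyl α-diazo esters, together with carbenoid macrocyclisation onto remote π-nucleophiles. The twelve-membered ring closes end to end by electrophilic aromatic substitution, helped over intermolecular reaction by slow addition at high dilution and by the lactone ring, which already holds C3 next to the chain origin C4. The new stereocentre C3 is α to the lactone carbonyl and bonded to the pyrrole, hence readily epimerised, so the DBU stage should funnel mixture 20 into the 3,4-trans isomer 21 (3S) under control of the C4 centre, since only the trans isomer can hold both ansa bonds equatorial on the lactone ring, at the modest price of an axial C6 methyl group. The step needs carbon over nitrogen and α over β attack, which the innate reactivity of a 2-alkylpyrrole supplies, and carbenoid capture over 1,2-hydride shift from C4, which the bulky pivalate ligands and the low temperature are chosen to secure.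

**Step 9**
Reactants: 21 (3S,4S,6S)-ansa δ-lactone; 22 methyl propiolate
Product: 25 methyl 3-[(3S,4S,6S)-2-methoxy ansa-tetrahydropyran-2-yl]prop-2-ynoate (cyclic methyl ketal; C2 epimers), via lithium methyl propiolate 23 (not isolated), via lactol 24 (not isolated)
Conditions: 22, n-BuLi, THF, −78 °C; 21, −78 °C; AcOH; evaporate; MeOH, HC(OMe)3, CSA (10 mol %), rt
Reagents that add atoms: methanol, CO
Why: Lithium propiolate is nucleophilic enough for 1,2-addition to a lactone but too weakly basic to enolise C3 or deprotonate the pyrrole N–H, the tetrahedral alkoxide resists a second addition at −78 °C, and acid-catalysed ketalisation with orthoformate as water scavenger converts the lactol and its open hydroxy ynone form into one cyclic methyl ketal whose C2 configuration converges in step 12.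

**Step 10**
Reactants: 25 methyl 3-[(3S,4S,6S)-2-methoxy ansa-tetrahydropyran-2-yl]prop-2-ynoate
Product: 26 3-[(3S,4S,6S)-2-methoxy ansa-tetrahydropyran-2-yl]prop-2-ynamide
Conditions: NH3 (7 M in MeOH), −20 → 0 °C
Reagents that add atoms: ammonia, N
Why: Ammonolysis of an acetylenic ester at low temperature is faster than conjugate addition of ammonia, as in the classical preparation of acetylenic primary amides, so the ynoate should become the primary ynamide with the ketal untouched.

**Step 11**
Reactants: 26 3-[(3S,4S,6S)-2-methoxy ansa-tetrahydropyran-2-yl]prop-2-ynamide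
Product: 27 (E)-3-methoxy-3-[(3S,4S,6S)-2-methoxy ansa-tetrahydropyran-2-yl]prop-2-enamide
Conditions: NaOMe (0.3 equiv), MeOH, rt → 40 °C
Reagents that add atoms: methanol, CO
Why: With the ketone masked as the ketal, the amide carbonyl is the only group activating the alkyne, so base-catalysed Michael addition of methanol places the methoxy group on the carbon next to C2, and reversible addition should favour the E isomer with the amide cis to C2 (any Z isomer converges under the acid of step 12).

**Step 12**
Reactants: 27 (E)-3-methoxy-3-[(3S,4S,6S)-2-methoxy ansa-tetrahydropyran-2-yl]prop-2-enamide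
Product: 28 spiro lactam (4-methoxy-1,5-dihydro-2H-pyrrol-2-one whose C5 is the R-configured C2 of the ansa tetrahydropyran)
Conditions: CSA (10 mol %), CH2Cl2, 4 Å molecular sieves, 0 °C → rt
Reagents that add atoms: none
Why: Acid ionises the anomeric methoxy group to the ring oxocarbenium ion, the cis amide nitrogen traps it in a 5-exo closure to the N-acyl N,O-spiroaminal, and because ionisation is reversible (oxygen attack to the iminolactone also reverts) the spiro carbon should settle in the R configuration, in which nitrogen is axial (anomeric effect) on the chair that keeps the two ansa bonds at C3 and C4 equatorial and the N–H, not the bulkier ring B carbon, lies syn to the axial C6 methyl group.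

**Step 13**
Reactants: 28 spiro lactam
Product: 29 imidoyl triflate (3-methoxy-5-(trifluoromethylsulfonyloxy)-2H-pyrrole spiro-fused at its C2 to the ansa tetrahydropyran)
Conditions: (CF3SO2)2O, 2,6-di-tert-butyl-4-methylpyridine, CH2Cl2, −78 → −20 °C; crude 29 used at once
Reagents that add atoms: trifluoromethanesulfonic anhydride, O=S(=O)(OS(=O)(=O)C(F)(F)F)C(F)(F)F
Why: O-sulfonylation of a secondary lactam with triflic anhydride and a hindered pyridine gives the imidoyl triflate, the established activation of 4-methoxy-3-pyrrolin-2-ones for cross-coupling, and since the vinylogous carbamate oxygen is the most nucleophilic site, the low temperature and non-nucleophilic base should spare the ansa pyrrole and the spiroaminal.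

**Step 14**
Reactants: 29 imidoyl triflate; 30 [1-(tert-butoxycarbonyl)-1H-pyrrol-2-yl]boronic acid
Product: 32 premarineosin A, via N-Boc premarineosin A 31 (not isolated)
Conditions: Pd(PPh3)4 (5 mol %), Na2CO3 (2 M aq.), 1,2-dimethoxyethane, 80 °C; then NaOMe, MeOH, rt
Reagents that add atoms: none
Why: Suzuki–Miyaura coupling of the imidoyl triflate with the N-Boc pyrrol-2-ylboronic acid forms the ring A–ring B bond at the sp2 carbon, and methoxide then cleaves the carbamate from the electron-poor pyrrole nitrogen, neither event touching a stereocentre.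

**Compound list**
1 | (S)-propylene oxide | C[C@H]1CO1 | starting material
2 | ethyl propiolate | CCOC(=O)C#C | starting material
3 | lithium ethyl propiolate | [Li+].[C-]#CC(=O)OCC | intermediate
4 | ethyl (S)-5-hydroxyhex-2-ynoate | C[C@H](O)CC#CC(=O)OCC | intermediate
5 | ethyl (2Z,5S)-5-hydroxyhex-2-enoate | C[C@H](O)C/C=C\C(=O)OCC | intermediate
6 | (S)-6-methyl-5,6-dihydro-2H-pyran-2-one | C[C@H]1CC=CC(=O)O1 | intermediate
7 | 7-bromoheptanoic acid | OC(=O)CCCCCCBr | starting material
8 | pyrrole | c1cc[nH]c1 | starting material
9 | 7-bromoheptanoyl chloride | ClC(=O)CCCCCCBr | intermediate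
10 | pyrrol-1-ylmagnesium bromide | Br[Mg]n1cccc1 | intermediate
11 | 7-bromo-1-(1H-pyrrol-2-yl)heptan-1-one | O=C(CCCCCCBr)c1ccc[nH]1 | intermediate
12 | 2-(7-bromoheptyl)-1H-pyrrole | BrCCCCCCCc1ccc[nH]1 | intermediate
13 | 2-(7-bromoheptyl)-1-(tert-butyldimethylsilyl)-1H-pyrrole | BrCCCCCCCc1cccn1[Si](C)(C)C(C)(C)C | intermediate
14 | {7-[1-(tert-butyldimethylsilyl)-1H-pyrrol-2-yl]heptyl}magnesium bromide | Br[Mg]CCCCCCCc1cccn1[Si](C)(C)C(C)(C)C | intermediate
15 | trimethylsilyl ketene acetal of 16 (4,6-trans) | C[Si](C)(C)OC1=C[C@@H](CCCCCCCc2cccn2[Si](C)(C)C(C)(C)C)C[C@H](C)O1 | intermediate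
16 | (4S,6S)-4-{7-[1-(tert-butyldimethylsilyl)-1H-pyrrol-2-yl]heptyl}-6-methyltetrahydro-2H-pyran-2-one | O=C1O[C@@H](C)C[C@H](CCCCCCCc2cccn2[Si](C)(C)C(C)(C)C)C1 | intermediate
17 | 3-(trifluoroacetyl) derivative of 16 (C3 epimers and enol) | O=C1O[C@@H](C)C[C@H](CCCCCCCc2cccn2[Si](C)(C)C(C)(C)C)C1C(=O)C(F)(F)F | intermediate
18 | (4S,6S)-3-diazo-4-{7-[1-(tert-butyldimethylsilyl)-1H-pyrrol-2-yl]heptyl}-6-methyltetrahydro-2H-pyran-2-one | O=C1O[C@@H](C)C[C@H](CCCCCCCc2cccn2[Si](C)(C)C(C)(C)C)C1=[N+]=[N-] | intermediate
19 | (4S,6S)-3-diazo-6-methyl-4-[7-(1H-pyrrol-2-yl)heptyl]tetrahydro-2H-pyran-2-one | O=C1O[C@@H](C)C[C@H](CCCCCCCc2ccc[nH]2)C1=[N+]=[N-] | intermediate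
20 | ansa δ-lactone as a mixture of C3 epimers (4S,6S) | O=C1O[C@@H](C)C[C@@H]2CCCCCCCc3ccc([nH]3)C21 | intermediate
21 | (3S,4S,6S)-ansa δ-lactone (C3 on pyrrole C2, C4 linked by (CH2)7 to pyrrole C5) | O=C1O[C@@H](C)C[C@@H]2CCCCCCCc3ccc([nH]3)[C@H]21 | intermediate
22 | methyl propiolate | COC(=O)C#C | starting material
23 | lithium methyl propiolate | [Li+].[C-]#CC(=O)OC | intermediate
24 | methyl 3-[(3S,4S,6S)-2-hydroxy ansa-tetrahydropyran-2-yl]prop-2-ynoate (lactol, C2 epimers) | COC(=O)C#CC1(O)O[C@@H](C)C[C@@H]2CCCCCCCc3ccc([nH]3)[C@H]21 | intermediate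
25 | methyl 3-[(3S,4S,6S)-2-methoxy ansa-tetrahydropyran-2-yl]prop-2-ynoate (C2 epimers) | COC(=O)C#CC1(OC)O[C@@H](C)C[C@@H]2CCCCCCCc3ccc([nH]3)[C@H]21 | intermediate
26 | 3-[(3S,4S,6S)-2-methoxy ansa-tetrahydropyran-2-yl]prop-2-ynamide (C2 epimers) | NC(=O)C#CC1(OC)O[C@@H](C)C[C@@H]2CCCCCCCc3ccc([nH]3)[C@H]21 | intermediate
27 | (E)-3-methoxy-3-[(3S,4S,6S)-2-methoxy ansa-tetrahydropyran-2-yl]prop-2-enamide (C2 epimers) | NC(=O)/C=C(/OC)C1(OC)O[C@@H](C)C[C@@H]2CCCCCCCc3ccc([nH]3)[C@H]21 | intermediate
28 | spiro lactam (spiro carbon R; 3S,4S,6S) | COC1=CC(=O)N[C@]12O[C@@H](C)C[C@@H]1CCCCCCCc3ccc([nH]3)[C@H]12 | intermediate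
29 | imidoyl triflate of 28 | COC1=CC(OS(=O)(=O)C(F)(F)F)=N[C@]12O[C@@H](C)C[C@@H]1CCCCCCCc3ccc([nH]3)[C@H]12 | intermediate
30 | [1-(tert-butoxycarbonyl)-1H-pyrrol-2-yl]boronic acid | CC(C)(C)OC(=O)n1cccc1B(O)O | starting material
31 | N-Boc premarineosin A (Boc on ring A nitrogen) | COC1=CC(c2cccn2C(=O)OC(C)(C)C)=N[C@]12O[C@@H](C)C[C@@H]1CCCCCCCc3ccc([nH]3)[C@H]12 | intermediate
32 | premarineosin A | COC1=CC(c2ccc[nH]2)=N[C@]12O[C@@H](C)C[C@@H]1CCCCCCCc3ccc([nH]3)[C@H]12 | target

**Step count and risks**
Total steps: 14. Longest linear sequence: 12 steps (steps 3 to 14, from 7 and 8).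

Steps most likely to fail:

1. Step 8. A 1,2-hydride shift from C4 to the carbenoid carbon, carbenoid dimerisation or intermolecular alkylation may outrun the slow twelve-membered closure. The fallback forms the same C3–C5(ring C) bond by oxidative enolate–pyrrole coupling; it sets out from 16 and returns at 21. Bu4NF in THF at 0 °C removes the N-silyl group to give (4S,6S)-6-methyl-4-[7-(1H-pyrrol-2-yl)heptyl]tetrahydro-2H-pyran-2-one F1. LiN(SiMe3)2 (2.2 equiv) in THF at −78 °C then forms the pyrrolide–lactone enolate dianion. Divalent copper 2-ethylhexanoate, Cu(O2CCH(C2H5)C4H9)2, added at high dilution, should oxidise it so that the α-carbonyl radical is captured by the pyrrole α-carbon. Equilibration with DBU as in step 8 would give 21.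

2. Step 13. Triflic anhydride may attack the electron-rich ansa pyrrole, or the imidoyl triflate may hydrolyse before it couples. The fallback activates the lactam through sulfur; it sets out from 28 and returns at 31, which is then taken through the methoxide stage of step 14. Thionation with 2,4-bis(4-methoxyphenyl)-1,3,2,4-dithiadiphosphetane 2,4-disulfide (Lawesson reagent) in THF at 50 °C should give the thiolactam F4. MeI and K2CO3 in acetone should alkylate sulfur to give the 5-methylthio-2H-pyrrole F5. Liebeskind–Srogl coupling of F5 with 30 (Pd2(dba)3, tri(2-furyl)phosphine, Cu(O2CC4H3S), the thiophene-2-carboxylate of monovalent copper, THF, 50 °C) should then give 31 under neutral conditions.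

3. Step 12. Facial selectivity at the spiro carbon may be poor under equilibrating acid, or the oxocarbenium ion may lose the C3 proton to give the conjugated enol ether. The fallback brings nitrogen in kinetically and closes the lactam without acid; it sets out from 25 and returns at 28. NaOMe in MeOH should add methanol across the ynoate to give methyl (E)-3-methoxy-3-[(3S,4S,6S)-2-methoxy ansa-tetrahydropyran-2-yl]prop-2-enoate F2. Me3SiN3 with Me3SiOSO2CF3 (cat.) in MeCN at −40 °C should replace the anomeric methoxy group by axial azide attack on the oxocarbenium ion, giving the configurationally fixed anomeric azide F3. Staudinger reduction with PMe3 in wet THF would release the anomeric amine, which should acylate on the neighbouring cis ester faster than the aminal can open, giving 28.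

**Further compounds**
F1 | step 8 | (4S,6S)-6-methyl-4-[7-(1H-pyrrol-2-yl)heptyl]tetrahydro-2H-pyran-2-one | O=C1O[C@@H](C)C[C@H](CCCCCCCc2ccc[nH]2)C1
F2 | step 12 | methyl (E)-3-methoxy-3-[(3S,4S,6S)-2-methoxy ansa-tetrahydropyran-2-yl]prop-2-enoate | COC(=O)/C=C(/OC)C1(OC)O[C@@H](C)C[C@@H]2CCCCCCCc3ccc([nH]3)[C@H]21
F3 | step 12 | methyl (E)-3-[(2R,3S,4S,6S)-2-azido ansa-tetrahydropyran-2-yl]-3-methoxyprop-2-enoate (azide axial) | COC(=O)/C=C(/OC)[C@]1(N=[N+]=[N-])O[C@@H](C)C[C@@H]2CCCCCCCc3ccc([nH]3)[C@H]21
F4 | step 13 | thiolactam corresponding to 28 | COC1=CC(=S)N[C@]12O[C@@H](C)C[C@@H]1CCCCCCCc3ccc([nH]3)[C@H]12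
F5 | step 13 | 3-methoxy-5-(methylthio)-2H-pyrrole spiro-fused at C2 to the ansa tetrahydropyran | COC1=CC(SC)=N[C@]12O[C@@H](C)C[C@@H]1CCCCCCCc3ccc([nH]3)[C@H]12
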